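**Retrosynthetic overview**
1. Key disconnection: the two C–O bonds of ring C (the pendant 4-methoxy-2-pyranone), O–CH3 and the enol-lactone O–C(=O). Ring C is closed last from an open-chain 3,5-dioxo ester on the cyclobutane.
2. Keeping ring C open gives an enolised 1,3-diketone, a bidentate handle for a chiral Lewis acid. Ring B (cyclobutane) then comes from an enantioselective crossed [2+2] between the enone of methyl (6E)-3,5-dioxo-7-phenylhept-6-enoate and the C5=C6 bond of 4-methoxy-6-(2-phenylethyl)-2H-pyran-2-one; all four stereocenters are set there.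
3. Ring A (the bicyclic dihydropyranone) is not built; it is the pyranone ring of the phenethylpyranone, carried in with its C–O bond in place.
4. Partners: acetoacetate dianion + cinnamoyl Weinreb amide; 4-methoxy-6-methyl-2H-pyran-2-one + benzyl bromide.
5. Ring order: A (bought) → B ([2+2]) → C (C–O lactonisation, then O-methylation).

The enantiomer of the ligand that gives the configuration drawn is fixed in a test run, and the route is written for it.

**Step 1**
Reactants: 1 methyl acetoacetate; 2 (2E)-N-methoxy-N-methyl-3-phenylprop-2-enamide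
Product: 4 methyl (6E)-3,5-dioxo-7-phenylhept-6-enoate, via dilithium dienolate of methyl acetoacetate 3 (not isolated)
Conditions: LiN(i-Pr)2 (2.2 equiv), THF, −78 to 0 °C; then 2, −78 to −20 °C; 1 M HCl
Reagents that add atoms: none
Why: Claisen-type γ-acylation of the Weiler dianion by a Weinreb amide, whose chelated tetrahedral adduct survives until the acid quench and so stops over-addition; no stereocenter is formed and the E-alkene is untouched.

**Step 2**
Reactants: 5 4-methoxy-6-methyl-2H-pyran-2-one; 6 benzyl bromide
Product: 8 4-methoxy-6-(2-phenylethyl)-2H-pyran-2-one, via 6-(lithiomethyl)-4-methoxy-2H-pyran-2-one 7 (not isolated)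
Conditions: LiN(i-Pr)2 (1.1 equiv), THF/DMPU, −78 °C; then 6, −78 to −20 °C
Reagents that add atoms: none
Why: Kinetic deprotonation of the vinylogous 6-methyl group followed by SN2 benzylation (enolate alkylation, the established way to this kavalactone); no stereocenter is formed.

**Step 3**
Reactants: 4 methyl (6E)-3,5-dioxo-7-phenylhept-6-enoate; 8 4-methoxy-6-(2-phenylethyl)-2H-pyran-2-one
Product: 9 methyl 5-[(1R,6S,7S,8R)-5-methoxy-3-oxo-7-phenyl-1-(2-phenylethyl)-2-oxabicyclo[4.2.0]oct-4-en-8-yl]-3,5-dioxopentanoate
Conditions: Sc(OTf)3 (10 mol %), t-Bu-PyBox (15 mol %) of the required handedness, Ru(bpy)3(PF6)2 (2.5 mol %), 8 (5 equiv, excess recovered), i-PrOAc/MeCN 3:1, 455 nm LEDs, −20 °C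
Reagents that add atoms: none
Why: Proposed new method: the enolised 1,3-diketone of 4 binds Sc(OTf)3/t-Bu-PyBox as a six-membered chelate, which should lower its triplet energy enough for Ru(bpy)3(PF6)2 to sensitise only the bound enone while free 4 and 8 stay dark (no racemic background, no pyranone photochemistry); the triplet α-carbon adds to C6 of 8 to give the most stabilised 1,4-diradical (benzylic plus pyranone-delocalised), which closes to the cyclobutane after intersystem crossing; ring A forces the cis ring fusion, the E-alkene ends as phenyl trans to acyl, the flat phenyl is expected to stack over ring A while the bulky scandium chelate sits on the side of the flexible phenethyl chain, and the tert-butyl groups of the ligand shield one enone face to fix the absolute configuration; the closest known reaction is the chiral-Lewis-acid-catalysed, triplet-sensitised enantioselective [2+2] photocycloaddition of 2'-hydroxychalcones with dienes and styrenes.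

**Step 4**
Reactants: 9 methyl 5-[(1R,6S,7S,8R)-5-methoxy-3-oxo-7-phenyl-1-(2-phenylethyl)-2-oxabicyclo[4.2.0]oct-4-en-8-yl]-3,5-dioxopentanoate
Product: 11 (1R,6S,7S,8S)-5-methoxy-8-(4-methoxy-2-oxo-2H-pyran-6-yl)-7-phenyl-1-(2-phenylethyl)-2-oxabicyclo[4.2.0]oct-4-en-3-one, via hydroxypyranone 10 (not isolated)
Conditions: DBU (1.2 equiv), PhMe, 40 °C; then K2CO3, Me2SO4, acetone, 50 °C (one pot)
Reagents that add atoms: dimethyl sulfate, COS(=O)(=O)OC
Why: Harris-type enol-lactonisation of the 3,5-dioxo ester (the enolate oxygen of the ketone next to the cyclobutane attacks the ester, forming the O–C(=O) bond of ring C and expelling methanol) followed by Williamson-type O-methylation of the vinylogous acid to the 4-methoxy-2-pyranone; the four stereocenters are untouched because the diketonate anion formed first keeps the cyclobutane C–H next to the ketone from being deprotonated.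

**Compound list**
1 | methyl acetoacetate (methyl 3-oxobutanoate) | COC(=O)CC(C)=O | starting material
2 | (2E)-N-methoxy-N-methyl-3-phenylprop-2-enamide (cinnamoyl Weinreb amide) | CON(C)C(=O)/C=C/c1ccccc1 | starting material
3 | dilithium dienolate of methyl acetoacetate | C=C(O[Li])C=C(OC)O[Li] | intermediate
4 | methyl (6E)-3,5-dioxo-7-phenylhept-6-enoate (drawn as the triketo form; mostly enolised) | COC(=O)CC(=O)CC(=O)/C=C/c1ccccc1 | intermediate
5 | 4-methoxy-6-methyl-2H-pyran-2-one | COc1cc(C)oc(=O)c1 | starting material
6 | benzyl bromide | BrCc1ccccc1 | starting material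
7 | 6-(lithiomethyl)-4-methoxy-2H-pyran-2-one | [Li]Cc1cc(OC)cc(=O)o1 | intermediate
8 | 4-methoxy-6-(2-phenylethyl)-2H-pyran-2-one | COc1cc(CCc2ccccc2)oc(=O)c1 | intermediate
9 | methyl 5-[(1R,6S,7S,8R)-5-methoxy-3-oxo-7-phenyl-1-(2-phenylethyl)-2-oxabicyclo[4.2.0]oct-4-en-8-yl]-3,5-dioxopentanoate (cis-fused; phenyl on the face of ring A; acyl chain trans to phenyl, on the face of the phenethyl group) | COC1=CC(=O)O[C@]2(CCc3ccccc3)[C@H]1[C@H](c1ccccc1)[C@H]2C(=O)CC(=O)CC(=O)OC | intermediate
10 | (1R,6S,7S,8S)-8-(4-hydroxy-2-oxo-2H-pyran-6-yl)-5-methoxy-7-phenyl-1-(2-phenylethyl)-2-oxabicyclo[4.2.0]oct-4-en-3-one | COC1=CC(=O)O[C@]2(CCc3ccccc3)[C@H]1[C@H](c1ccccc1)[C@H]2c1cc(O)cc(=O)o1 | intermediate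
11 | (1R,6S,7S,8S)-5-methoxy-8-(4-methoxy-2-oxo-2H-pyran-6-yl)-7-phenyl-1-(2-phenylethyl)-2-oxabicyclo[4.2.0]oct-4-en-3-one (cis-fused; phenyl on the face of ring A; pyranone trans to phenyl, on the face of the phenethyl group) | COC1=CC(=O)O[C@]2(CCc3ccccc3)[C@H]1[C@H](c1ccccc1)[C@H]2c1cc(OC)cc(=O)o1 | target

**Totals**
Total steps: 4. Longest linear sequence: 3 (steps 1, 3, 4).

**Steps most likely to fail**

Step 3 (the proposed new method). The risks are:
- low reactivity of the pyranone C5=C6 bond toward the bound triplet;
- the head-to-tail regioisomer;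
- the diastereomer with phenyl away from ring A, which simple steric arguments favour (the stacking rationale above is a design hypothesis, not a prediction);
- poor turnover, because product 9 is itself a chelator;
- low ee.

Fallback with known chemistry, setting out from 4 (with 8) and coming back at 11: 4 is closed and methylated as in step 4 (DBU; then K2CO3, Me2SO4) to 4-methoxy-6-[(E)-2-phenylethenyl]-2H-pyran-2-one F1. F1 and 8 (5 equiv) are then irradiated (thioxanthone 10 mol %, 405 nm, MeCN, or as a co-ground solid at 365 nm) in a crossed [2+2] photodimerisation of the kind known for styrylpyrones. The head-to-head adduct is isolated on silica as a racemate, that is 11 together with its mirror image (1S,6R,7R,8R)-5-methoxy-8-(4-methoxy-2-oxo-2H-pyran-6-yl)-7-phenyl-1-(2-phenylethyl)-2-oxabicyclo[4.2.0]oct-4-en-3-one F2. F2 is removed by preparative chiral SFC, which returns the route at 11.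

Step 1. The risks are conjugate addition of the dianion to the cinnamoyl unit and premature closure of 4 to the hydroxypyranone. Fallback setting out from 1 (through dianion 3) and coming back at 4: the dianion is added to cinnamaldehyde (clean 1,2-aldol, THF, −78 °C) to give methyl (6E)-5-hydroxy-3-oxo-7-phenylhept-6-enoate F3. The allylic alcohol of F3 is then oxidised with Dess–Martin periodinane (CH2Cl2, 0 °C) to 4.

Step 4. The risks are the isomeric 2-methoxy-4-pyranone from O-methylation at the other oxygen, and base-induced opening of ring A or epimerisation next to the ketone during the warm one-pot sequence. Fallback setting out from 9 and coming back at 11: ring C is closed with DBU at room temperature and 10 is isolated after an acidic work-up. It is then methylated under Mitsunobu conditions (MeOH, PPh3, DIAD, THF, 0 °C), a non-basic redox condensation known to alkylate only the 4-hydroxyl of 4-hydroxy-2-pyranones. This fallback makes no compound outside the list, F0.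

**Further compounds**
F1 | step 3 | 4-methoxy-6-[(E)-2-phenylethenyl]-2H-pyran-2-one (5,6-dehydrokawain) | COc1cc(/C=C/c2ccccc2)oc(=O)c1
F2 | step 3 | (1S,6R,7R,8R)-5-methoxy-8-(4-methoxy-2-oxo-2H-pyran-6-yl)-7-phenyl-1-(2-phenylethyl)-2-oxabicyclo[4.2.0]oct-4-en-3-one (enantiomer of 11) | COC1=CC(=O)O[C@@]2(CCc3ccccc3)[C@@H]1[C@@H](c1ccccc1)[C@@H]2c1cc(OC)cc(=O)o1
F3 | step 1 | methyl (6E)-5-hydroxy-3-oxo-7-phenylhept-6-enoate (racemic) | COC(=O)CC(=O)CC(O)/C=C/c1ccccc1
F0 | step 4 | none | none
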